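**Plan**
- Target: the (2S)-7-hydroxy-6,8-diprenylflavanone whose ring B is a 2,2-dimethyl-2H-chromene. The retrosynthesis first cuts three olefins: the CH=CH bond of the pyran ring of the chromene and the CH=CMe2 bonds of both prenyl groups. It then cuts the C2–aryl bond of the flavanone, and last the two aryl–allyl bonds at C6 and C8.
- Enabling feature: each isoprenoid unit holds exactly one olefin. One is the cis CH=CH of the six-membered pyran ring, lying between the ring B carbon ortho to the ether oxygen and the quaternary O–CMe2 carbon. The other two are the trisubstituted olefins of the prenyl groups on C6 and C8 of ring A. A 2-vinylaryl 1,1-dimethylallyl ether plus two allyl groups therefore gives all three in one ruthenium-carbene operation.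
- Forward order: ring A allyl groups by double Claisen rearrangement; pyranone ring (chromone) by enaminone cyclisation; ring B boronic acid in three steps; union by conjugate addition, which turns the chromone into the flavanone ring C; desilylation; then closure of the pyran ring with conversion of allyl into prenyl.
- Stereochemistry: the only stereocentre, C2 (S), is set by the chiral bisphosphine on rhodium in the conjugate addition. All later steps are neutral or buffered, so retro-oxa-Michael racemisation is avoided.

Key step: step 11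

Assumption: the sense of induction in step 9 is taken from the (S)-BINAP/cyclohexenone model, which predicts 2S for the (S)-biaryl bisphosphine; if a trial on the parent chromone shows the opposite sense, the (R)-ligand is used.

**Step 1**
Reactants: 1 2',4'-dihydroxyacetophenone
Product: 2 2',4'-bis(allyloxy)acetophenone
Conditions: allyl bromide (3 equiv), K2CO3 (4 equiv), DMF, 70 °C
Reagents that add atoms: allyl bromide, C=CCBr
Why: Williamson ether synthesis; excess allyl bromide in warm DMF should alkylate the free 4-OH and also the hydrogen-bonded 2-OH.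

**Step 2**
Reactants: 2 2',4'-bis(allyloxy)acetophenone
Product: 4 3',5'-diallyl-2',4'-dihydroxyacetophenone, via mono-rearranged phenol 3 (not isolated)
Conditions: PhNEt2, 200 °C, sealed tube, Ar
Reagents that add atoms: none
Why: two successive aromatic Claisen ([3,3]-sigmatropic) rearrangements; the 2-O-allyl group can reach only C3 because C1 carries the acetyl group, which leaves C5 as the only free ortho position for the 4-O-allyl group, and the other order of events should converge on the same 3,5-diallyl pattern by a para-Claisen path.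

**Step 3**
Reactants: 4 3',5'-diallyl-2',4'-dihydroxyacetophenone
Product: 5 3',5'-diallyl-2'-hydroxy-4'-(methoxymethoxy)acetophenone
Conditions: MOMCl (1.2 equiv), iPr2NEt, CH2Cl2, 0 °C to 25 °C
Reagents that add atoms: chloromethyl methyl ether, COCCl
Why: chemoselective O-alkylation; the 2-OH is held in a hydrogen bond to the acetyl carbonyl and should stay free, as is general for 2,4-dihydroxyacetophenones, and the MOM group keeps the amide acetal of step 4 from methylating the 4-OH.

**Step 4**
Reactants: 5 3',5'-diallyl-2'-hydroxy-4'-(methoxymethoxy)acetophenone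
Product: 8 6,8-diallyl-7-hydroxy-4H-chromen-4-one, via enaminone 6 (not isolated), via MOM-protected chromone 7 (not isolated)
Conditions: Me2NCH(OMe)2, toluene, 90 °C; concentrate; then conc. HCl, MeOH, 50 °C
Reagents that add atoms: N,N-dimethylformamide dimethyl acetal, COC(OC)N(C)C
Why: enaminone condensation of the methyl ketone followed by acid-promoted addition of the 2-OH and loss of dimethylamine closes the pyranone ring (standard chromone synthesis), and the same acid in methanol should cleave the MOM acetal.

**Step 5**
Reactants: 8 6,8-diallyl-7-hydroxy-4H-chromen-4-one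
Product: 9 6,8-diallyl-7-(tert-butyldimethylsilyloxy)-4H-chromen-4-one
Conditions: TBSCl, imidazole, DMF, 25 °C
Reagents that add atoms: tert-butyldimethylsilyl chloride, CC(C)(C)[Si](C)(C)Cl
Why: phenol silylation; the silyl ether keeps the chromone from being deactivated as a phenoxide in step 9 and can be removed later under buffered conditions.

**Step 6**
Reactants: 10 5-bromo-2-hydroxybenzaldehyde
Product: 11 4-bromo-2-vinylphenol
Conditions: MePPh3Br (2.3 equiv), KOtBu (2.3 equiv), THF, 0 °C to 25 °C; aq NH4Cl
Reagents that add atoms: methyltriphenylphosphonium bromide, C[P+](c1ccccc1)(c1ccccc1)c1ccccc1.[Br-]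
Why: Wittig methylenation; the first equivalent of ylide is used up as base by the phenol and the second converts the aldehyde into the vinyl group.

**Step 7**
Reactants: 11 4-bromo-2-vinylphenol
Product: 12 4-bromo-1-[(2-methylbut-3-en-2-yl)oxy]-2-vinylbenzene
Conditions: tert-butyl 2-methylbut-3-en-2-yl carbonate (1.3 equiv), Pd(PPh3)4 (2 mol %), 4 Å molecular sieves, THF, 0 °C
Reagents that add atoms: tert-butyl 2-methylbut-3-en-2-yl carbonate, C=CC(C)(C)OC(=O)OC(C)(C)C
Why: Tsuji–Trost O-allylation; decarboxylative ionisation gives a 1,1-dimethylallyl palladium cation and tert-butoxide, and the phenoxide should attack the more substituted terminus under kinetic control at 0 °C to give the tertiary ether, while the C–Br bond is inert to this catalyst at that temperature.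

**Step 8**
Reactants: 12 4-bromo-1-[(2-methylbut-3-en-2-yl)oxy]-2-vinylbenzene
Product: 15 {4-[(2-methylbut-3-en-2-yl)oxy]-3-vinylphenyl}boronic acid, via aryllithium 13 (not isolated), via lithium aryltrimethoxyborate 14 (not isolated)
Conditions: n-BuLi (1.05 equiv), THF, −78 °C; B(OMe)3 (2 equiv), −78 °C to 0 °C; sat. aq NH4Cl
Reagents that add atoms: trimethyl borate, COB(OC)OC; water, O
Why: bromine–lithium exchange, which at −78 °C should outrun addition of butyllithium to the styrene as in the preparation of vinylphenylboronic acids, followed by borate trapping; hydrolysis with NH4Cl spares the acid-sensitive tertiary allyl ether.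

**Step 9**
Reactants: 9 6,8-diallyl-7-(tert-butyldimethylsilyloxy)-4H-chromen-4-one; 15 {4-[(2-methylbut-3-en-2-yl)oxy]-3-vinylphenyl}boronic acid (2 equiv)
Product: 16 (S)-6,8-diallyl-7-(tert-butyldimethylsilyloxy)-2-{4-[(2-methylbut-3-en-2-yl)oxy]-3-vinylphenyl}chroman-4-one
Conditions: [RhOH(cod)]2 (3 mol %), (S)-6,6'-dimethoxy-2,2'-bis[bis(3,4,5-trifluorophenyl)phosphino]biphenyl (6.5 mol %), toluene/H2O, 25 °C
Reagents that add atoms: none
Why: rhodium-catalysed asymmetric 1,4-addition of an arylboronic acid to a chromone (Hayashi–Miyaura reaction), in which transmetalation gives an aryl–rhodium species that inserts the C2=C3 bond and the rhodium enolate is protonated by water; the chiral bisphosphine fixes the face of C2 that is arylated (catalyst control, 2S expected), and the base-free conditions at 25 °C should prevent ring opening of the product.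

**Step 10**
Reactants: 16 (S)-6,8-diallyl-7-(tert-butyldimethylsilyloxy)-2-{4-[(2-methylbut-3-en-2-yl)oxy]-3-vinylphenyl}chroman-4-one
Product: 17 (S)-6,8-diallyl-7-hydroxy-2-{4-[(2-methylbut-3-en-2-yl)oxy]-3-vinylphenyl}chroman-4-one
Conditions: Bu4NF (1.1 equiv), AcOH (1.2 equiv), THF, 0 °C
Reagents that add atoms: none
Why: fluoride-mediated desilylation; acetic acid protonates the phenoxide at once, so the base-sensitive C2 stereocentre should not be put at risk by retro-oxa-Michael opening.

**Step 11**
Reactants: 17 (S)-6,8-diallyl-7-hydroxy-2-{4-[(2-methylbut-3-en-2-yl)oxy]-3-vinylphenyl}chroman-4-one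
Product: 19 (S)-2-(2,2-dimethyl-2H-chromen-6-yl)-7-hydroxy-6,8-bis(3-methylbut-2-en-1-yl)chroman-4-one (the target natural product), via ring-closed diallyl chromene 18 (not isolated)
Conditions: RuCl2(=CHPh)(H2IMes)(PCy3) (second-generation Grubbs catalyst, 5 mol %), CH2Cl2 (0.005 M), 25 °C; then 2-methyl-2-butene (large excess), 40 °C, sealed tube
Reagents that add atoms: 2-methyl-2-butene, CC=C(C)C
Why: The ruthenium benzylidene should exchange first with the least hindered olefin of ring B, the styrene vinyl group; the resulting arylmethylidene then undergoes [2+2] cycloaddition with the neighbouring O–CMe2–CH=CH2 olefin, and the ruthenacyclobutane cycloreverts to the chromene with loss of ethylene (Chauvin mechanism). Once ring closure is complete, 2-methyl-2-butene is added and the same catalyst should convert both allyl groups into prenyl groups by cross-metathesis with loss of propene. The closest known reaction types are ring-closing metathesis of 2-vinylaryl allyl ethers to 2H-chromenes and cross-metathesis of o-allylphenols with 2-methyl-2-butene, here joined in one flask. The six-membered pyran ring closes by intramolecular alkylidene transfer between two terminal olefins held ortho to each other on ring B; the ring allows only the cis olefin, and the geminal methyl groups on the ether carbon favour the reactive conformer (Thorpe–Ingold effect). No stereocentre is formed, and C2 should be untouched under these neutral conditions. The step needs ring closure to precede cross-metathesis at the styrene, which is secured by high dilution and by withholding 2-methyl-2-butene; the allyl groups on C6 and C8 are meta to each other and cannot ring-close, any intermolecular allyl dimers are cut back to prenyl groups by the excess olefin, and the cyclic olefin next to a quaternary carbon and the trisubstituted prenyl olefins are poor substrates, so the reaction should stop at 19.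

**Compound list**
1 | 2',4'-dihydroxyacetophenone | CC(=O)c1ccc(O)cc1O | starting material
2 | 2',4'-bis(allyloxy)acetophenone | CC(=O)c1ccc(OCC=C)cc1OCC=C | intermediate
3 | 3'-allyl-4'-(allyloxy)-2'-hydroxyacetophenone (mono-rearranged phenol) | CC(=O)c1ccc(OCC=C)c(CC=C)c1O | intermediate
4 | 3',5'-diallyl-2',4'-dihydroxyacetophenone | CC(=O)c1cc(CC=C)c(O)c(CC=C)c1O | intermediate
5 | 3',5'-diallyl-2'-hydroxy-4'-(methoxymethoxy)acetophenone | CC(=O)c1cc(CC=C)c(OCOC)c(CC=C)c1O | intermediate
6 | (E)-1-[3,5-diallyl-2-hydroxy-4-(methoxymethoxy)phenyl]-3-(dimethylamino)prop-2-en-1-one (enaminone) | CN(C)/C=C/C(=O)c1cc(CC=C)c(OCOC)c(CC=C)c1O | intermediate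
7 | 6,8-diallyl-7-(methoxymethoxy)-4H-chromen-4-one (MOM-protected chromone) | O=c1ccoc2c(CC=C)c(OCOC)c(CC=C)cc12 | intermediate
8 | 6,8-diallyl-7-hydroxy-4H-chromen-4-one | O=c1ccoc2c(CC=C)c(O)c(CC=C)cc12 | intermediate
9 | 6,8-diallyl-7-(tert-butyldimethylsilyloxy)-4H-chromen-4-one | O=c1ccoc2c(CC=C)c(O[Si](C)(C)C(C)(C)C)c(CC=C)cc12 | intermediate
10 | 5-bromo-2-hydroxybenzaldehyde (5-bromosalicylaldehyde) | O=Cc1cc(Br)ccc1O | starting material
11 | 4-bromo-2-vinylphenol | C=Cc1cc(Br)ccc1O | intermediate
12 | 4-bromo-1-[(2-methylbut-3-en-2-yl)oxy]-2-vinylbenzene | C=Cc1cc(Br)ccc1OC(C)(C)C=C | intermediate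
13 | {4-[(2-methylbut-3-en-2-yl)oxy]-3-vinylphenyl}lithium (aryllithium) | [Li]c1ccc(OC(C)(C)C=C)c(C=C)c1 | intermediate
14 | lithium trimethoxy{4-[(2-methylbut-3-en-2-yl)oxy]-3-vinylphenyl}borate (lithium aryltrimethoxyborate) | [Li+].CO[B-](OC)(OC)c1ccc(OC(C)(C)C=C)c(C=C)c1 | intermediate
15 | {4-[(2-methylbut-3-en-2-yl)oxy]-3-vinylphenyl}boronic acid | OB(O)c1ccc(OC(C)(C)C=C)c(C=C)c1 | intermediate
16 | (S)-6,8-diallyl-7-(tert-butyldimethylsilyloxy)-2-{4-[(2-methylbut-3-en-2-yl)oxy]-3-vinylphenyl}chroman-4-one | C=CCc1cc2c(c(CC=C)c1O[Si](C)(C)C(C)(C)C)O[C@H](c1ccc(OC(C)(C)C=C)c(C=C)c1)CC2=O | intermediate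
17 | (S)-6,8-diallyl-7-hydroxy-2-{4-[(2-methylbut-3-en-2-yl)oxy]-3-vinylphenyl}chroman-4-one | C=CCc1cc2c(c(CC=C)c1O)O[C@H](c1ccc(OC(C)(C)C=C)c(C=C)c1)CC2=O | intermediate
18 | (S)-6,8-diallyl-2-(2,2-dimethyl-2H-chromen-6-yl)-7-hydroxychroman-4-one (ring-closed diallyl chromene) | C=CCc1cc2c(c(CC=C)c1O)O[C@H](c1ccc3c(c1)C=CC(C)(C)O3)CC2=O | intermediate
19 | (S)-2-(2,2-dimethyl-2H-chromen-6-yl)-7-hydroxy-6,8-bis(3-methylbut-2-en-1-yl)chroman-4-one (the target natural product) | CC(C)=CCc1cc2c(c(CC=C(C)C)c1O)O[C@H](c1ccc3c(c1)C=CC(C)(C)O3)CC2=O | target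

**Count**
Total steps: 11. Longest linear sequence: 8 steps (steps 1, 2, 3, 4, 5, 9, 10, 11, from compound 1); the ring B branch (steps 6, 7, 8) joins at step 9.

**Steps most likely to fail**

Step 11. The cross-metathesis partner may cap the styrene olefin before it ring-closes, ring closure may stall at the hindered tertiary allyl olefin, or ruthenium hydrides from catalyst decay may move the allyl double bonds into conjugation and so shorten the side chains. The fallback takes the two kinds of metathesis apart; it sets out from 9 and comes back to the route at 19. Cross-metathesis of 9 with 2-methyl-2-butene (RuCl2(=CHPh)(H2IMes)(PCy3), the second-generation Grubbs catalyst, CH2Cl2, 40 °C) would give 7-(tert-butyldimethylsilyloxy)-6,8-bis(3-methylbut-2-en-1-yl)-4H-chromen-4-one F1. Addition of 15 under the conditions of step 9 would give (S)-7-(tert-butyldimethylsilyloxy)-6,8-bis(3-methylbut-2-en-1-yl)-2-{4-[(2-methylbut-3-en-2-yl)oxy]-3-vinylphenyl}chroman-4-one F2. Desilylation as in step 10 would give the free phenol (S)-7-hydroxy-6,8-bis(3-methylbut-2-en-1-yl)-2-{4-[(2-methylbut-3-en-2-yl)oxy]-3-vinylphenyl}chroman-4-one F3. Ring closure of this phenol alone with the first-generation Grubbs catalyst RuCl2(=CHPh)(PCy3)2, which leaves trisubstituted prenyl olefins alone, would give 19.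

Step 9. The aryl–rhodium intermediate may insert into a terminal or styrene olefin, protodeboronation may outrun addition to the electron-rich chromone, facial discrimination may be insufficient, or the product may open by retro-oxa-Michael reaction and lose enantiopurity. The fallback builds ring C by chalcone cyclisation and separates the enantiomers; it sets out from 12 and 4 and comes back at 17. Bromine–lithium exchange of 12 as in step 8 (via 13) and addition of DMF would give lithium (dimethylamino){4-[(2-methylbut-3-en-2-yl)oxy]-3-vinylphenyl}methanolate F4, which on aqueous work-up gives 4-[(2-methylbut-3-en-2-yl)oxy]-3-vinylbenzaldehyde F5. Claisen–Schmidt condensation of this aldehyde with 4 (KOH, EtOH/H2O, 25 °C) would give (E)-1-(3,5-diallyl-2,4-dihydroxyphenyl)-3-{4-[(2-methylbut-3-en-2-yl)oxy]-3-vinylphenyl}prop-2-en-1-one F6. NaOAc in EtOH at 70 °C would close it by oxa-Michael addition to racemic 6,8-diallyl-7-hydroxy-2-{4-[(2-methylbut-3-en-2-yl)oxy]-3-vinylphenyl}chroman-4-one F7. Preparative HPLC on a cellulose tris(3,5-dimethylphenylcarbamate) phase would give 17 and its enantiomer (R)-6,8-diallyl-7-hydroxy-2-{4-[(2-methylbut-3-en-2-yl)oxy]-3-vinylphenyl}chroman-4-one F8, which is returned to the base-mediated equilibration.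

Step 7. The allylpalladium intermediate may equilibrate and give the linear prenyl ether, the catalyst may insert into the C–Br bond, or the o-vinylphenol may polymerise. The fallback makes the tertiary ether without palladium allyl chemistry and before the vinyl group exists; it sets out from 10 and comes back at 12. Alkylation of 10 with 3-chloro-3-methylbut-1-yne (DBU, CuCl2 cat., MeCN, 0 °C) would give 5-bromo-2-[(2-methylbut-3-yn-2-yl)oxy]benzaldehyde F9. Semi-hydrogenation over Lindlar catalyst (Pd on CaCO3 poisoned with Pb(OAc)2, quinoline, H2, EtOAc) would give 5-bromo-2-[(2-methylbut-3-en-2-yl)oxy]benzaldehyde F10. Wittig methylenation (MePPh3Br, KOtBu, THF, 0 °C) would give 12.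

**Further compounds**
F1 | step 11 | 7-(tert-butyldimethylsilyloxy)-6,8-bis(3-methylbut-2-en-1-yl)-4H-chromen-4-one | O=c1ccoc2c(CC=C(C)C)c(O[Si](C)(C)C(C)(C)C)c(CC=C(C)C)cc12
F2 | step 11 | (S)-7-(tert-butyldimethylsilyloxy)-6,8-bis(3-methylbut-2-en-1-yl)-2-{4-[(2-methylbut-3-en-2-yl)oxy]-3-vinylphenyl}chroman-4-one | CC(C)=CCc1cc2c(c(CC=C(C)C)c1O[Si](C)(C)C(C)(C)C)O[C@H](c1ccc(OC(C)(C)C=C)c(C=C)c1)CC2=O
F3 | step 11 | (S)-7-hydroxy-6,8-bis(3-methylbut-2-en-1-yl)-2-{4-[(2-methylbut-3-en-2-yl)oxy]-3-vinylphenyl}chroman-4-one | CC(C)=CCc1cc2c(c(CC=C(C)C)c1O)O[C@H](c1ccc(OC(C)(C)C=C)c(C=C)c1)CC2=O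
F4 | step 9 | lithium (dimethylamino){4-[(2-methylbut-3-en-2-yl)oxy]-3-vinylphenyl}methanolate | [Li+].CN(C)C([O-])c1ccc(OC(C)(C)C=C)c(C=C)c1
F5 | step 9 | 4-[(2-methylbut-3-en-2-yl)oxy]-3-vinylbenzaldehyde | O=Cc1ccc(OC(C)(C)C=C)c(C=C)c1
F6 | step 9 | (E)-1-(3,5-diallyl-2,4-dihydroxyphenyl)-3-{4-[(2-methylbut-3-en-2-yl)oxy]-3-vinylphenyl}prop-2-en-1-one | C=CCc1cc(C(=O)/C=C/c2ccc(OC(C)(C)C=C)c(C=C)c2)c(O)c(CC=C)c1O
F7 | step 9 | racemic 6,8-diallyl-7-hydroxy-2-{4-[(2-methylbut-3-en-2-yl)oxy]-3-vinylphenyl}chroman-4-one | C=CCc1cc2c(c(CC=C)c1O)OC(c1ccc(OC(C)(C)C=C)c(C=C)c1)CC2=O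
F8 | step 9 | (R)-6,8-diallyl-7-hydroxy-2-{4-[(2-methylbut-3-en-2-yl)oxy]-3-vinylphenyl}chroman-4-one | C=CCc1cc2c(c(CC=C)c1O)O[C@@H](c1ccc(OC(C)(C)C=C)c(C=C)c1)CC2=O
F9 | step 7 | 5-bromo-2-[(2-methylbut-3-yn-2-yl)oxy]benzaldehyde | O=Cc1cc(Br)ccc1OC(C)(C)C#C
F10 | step 7 | 5-bromo-2-[(2-methylbut-3-en-2-yl)oxy]benzaldehyde | O=Cc1cc(Br)ccc1OC(C)(C)C=C
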